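The noon run is the very flask that is asked about, followed so far to 6.00 min; what it holds at 15 min is the question.

- noon: substrate 0.10 M; gas phase 19 mM (held); the very flask that is asked about, followed so far
- flask: substrate 0.10 M; gas phase 19 mM (held); time 15 min

noon run (percent of the substrate charged)

| time / min | target / % | substrate / % |
|---|---|---|
| 0.500 | 3.2 | 97.9 |
| 0.833 | 6.0 | 93.2 |
| 1.50 | 12.8 | 86.8 |
| 3.00 | 26.7 | 69.7 |
| 6.00 | 43.3 | 44.4 |

(scatter of a reading: 0.5 percentage points)

- at the start none of the gas phase is in solution

- the target standing at 15 min, as a percentage of the substrate charged
- the change that raises the amount of target at 15 min, in percent of the substrate charged most ("none" if none brings more than 2 percentage points) (grey / green / none)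
- amount of target at 15 min, in percent of the substrate charged, after green

- grey: doubling the saturation concentration of gas phase, all else as stated
- green: doubling the transfer coefficient of the gas phase, all else as stated

In the first instants none of the gas phase is in solution, and at 1.50 min target and substrate leave a gap of 0.4 percentage points against the charge, with a scatter of 0.5 points on each reading. In the middle of the run, between 3.00 min and 6.00 min, that gap grows from 3.6 points to 12 points, so target is leaving for something unseen.

Let A and P be substrate and target in percent of the charge, with substrate falling as k·A and target leaving as k′·P. Dividing one rate by the other removes time: the growth of the gap, over the mean target times the logarithm of the substrate ratio, gives κ = 0.551, the selectivity factor k′/k, the target's fractional loss per fractional loss of substrate. This is a reading from the noon run between those two times, and it carries the scatter of those readings.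

Target rises while A/(κP), made over used, exceeds one, and on this reckoning its summit lies at substrate 26.5 % and target 48.1 %. Toward the end, with k read at 0.150 /min and carried forward unchanged, this reckoning puts substrate at 11.5 % at 15 min, lower than the summit's level. This reckoning therefore puts the target at 42.0 %, with the ratio at 0.497, under one, so target is on its falling side by then. More gas, taken to speed the substrate's step, is judged to move target further down that side, and so this reckoning expects no useful gain from either change.

The forecast gives 40 % (from 35 % to 45 %), best none, and 35 % after green (from 28 % to 43 %), on the ground that “More gas only hastens the approach to the peak and beyond.” The reckoning above stands 2 points higher.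

The flask gives 44.4 % and best none, with grey at −4.2 points and green at −1.3 points, and 43.1 % after green.

    gas phase ⇌ dissolved gas, rate k1*(csat - [dissolved gas]) (kL = 1.60 /min)
    target ⇌ isomer of the product (K = 15.0, k = 0.0850 /min)
    substrate + dissolved gas → target (k = 12.0 /M/min)
    dissolved gas → decomposed reagent (k = 0.0660 /min)

At 15.0 min the isomer of the product stands in the flask at 47.4 %. With κ, the flask's substrate 8.21 % and target 44.4 % give A/(κP) = 0.336, under one. Read at 10 min, the neighbour flask holds substrate 22.0 % and target 49.9 %, and its ratio stands at 0.800.

The readings were generated by integration for substances that don't exist, and the scatter is random.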